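## Retrosynthetic overview
1. Hanultarin ⇒ (global desilylation) tri-O-TIPS-hanultarin ⇒ (ester C–O) C2-symmetric (R,R)-diol + O-TIPS-ferulic acid. The two CH2OH groups are homotopic, so only one monoester exists and acyl migration is degenerate.
2. (R,R)-Diol ⇒ (reductive auxiliary removal) C2-symmetric (R,R)-2,3-dibenzylsuccinyl bis-imide.
3. Key step: the central C8–C8′ bond and both stereocentres are made in one operation by oxidative homocoupling of a single chiral imide enolate. This replaces the usual Stobbe or stepwise β-benzylbutyrolactone alkylation route.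
4. Imide ⇒ dihydroferulic acid + valine-derived (4S)-oxazolidinone.
5. Rings: none are formed. All three arenes are bought intact, and the oxazolidinone is a recoverable auxiliary.

Assumption: CIP analysis of the given SMILES gives (R) at both sp3 stereocentres, which is the (−)-secoisolariciresinol series, and an E alkene. Hydrolysis of the transient silyl ester during work-up is counted as part of the silylation step.

## Route

**Step 1**
Reactants: 1, 3-(4-hydroxy-3-methoxyphenyl)propanoic acid (dihydroferulic acid); 2, chlorotriisopropylsilane (TIPSCl)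
Product: 3, 3-[3-methoxy-4-(triisopropylsilyloxy)phenyl]propanoic acid
Conditions: TIPSCl (2.4 equiv), imidazole (5 equiv), DMF, rt, 16 h; then K2CO3, THF/MeOH/H2O, rt, 1 h; 10% citric acid
Reagents that add atoms: TIPSCl, CC(C)[Si](Cl)(C(C)C)C(C)C
Why: In this silyl protection, phenol and acid are both silylated, and the labile silyl ester is then hydrolysed selectively by mild carbonate while the hindered aryl TIPS ether survives.

**Step 2**
Reactants: 3; 4, (4S)-4-isopropyl-1,3-oxazolidin-2-one
Product: 5, (4S)-4-isopropyl-3-{3-[3-methoxy-4-(triisopropylsilyloxy)phenyl]propanoyl}-1,3-oxazolidin-2-one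
Conditions: PivCl, Et3N, THF, −20 → 0 °C; then LiCl, 4, rt, 12 h
Reagents that add atoms: (4S)-4-isopropyloxazolidin-2-one, CC(C)[C@H]1COC(=O)N1
Why: This is a mixed-anhydride N-acylation of an Evans auxiliary, in which the LiCl-activated oxazolidinone attacks the unhindered carbonyl of the pivalic mixed anhydride and no stereocentre is touched.

**Step 3 (key step)**
Reactants: 5 (2 molecules)
Product: 6, (2R,3R)-2,3-bis[3-methoxy-4-(triisopropylsilyloxy)benzyl]-1,4-bis[(4S)-4-isopropyl-2-oxo-1,3-oxazolidin-3-yl]butane-1,4-dione
Conditions: LDA (1.1 equiv), THF (0.25 M), −78 °C, 45 min; TiCl4 (1.1 equiv), −78 °C → rt, 12 h; aq NH4Cl; chromatography or crystallisation to remove the minor (R,S) isomer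
Reagents that add atoms: none
Why: In this oxidative enolate homocoupling (Ti(IV)→Ti(III) one-electron oxidation of the chelated Z-imide enolate), each α-carbon forms the new C–C bond on the face anti to the C4 isopropyl group, so the (4S)-auxiliary gives the (R,R)-dimer as the major product, and the other isomers are diastereomers that can be separated to give a stereopure compound.

**Step 4**
Reactants: 6
Product: 7, (2R,3R)-2,3-bis[3-methoxy-4-(triisopropylsilyloxy)benzyl]butane-1,4-diol (4,4′-di-O-TIPS-(−)-secoisolariciresinol); auxiliary 4 is recovered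
Conditions: LiBH4 (6 equiv), MeOH (6 equiv), THF, 0 °C → rt, 6 h; aq Rochelle salt
Reagents that add atoms: none
Why: In this reductive cleavage of N-acyloxazolidinones, hydride attacks the exocyclic imide carbonyls, any hydroxy-imide that lactonises is reduced on to the same diol, and the non-enolising conditions retain both centres, which stay (R,R) because CH2OH keeps the CIP rank of C=O.

**Step 5**
Reactants: 8, (E)-ferulic acid; 2, TIPSCl
Product: 9, (E)-3-[3-methoxy-4-(triisopropylsilyloxy)phenyl]prop-2-enoic acid
Conditions: TIPSCl (2.4 equiv), imidazole (5 equiv), DMF, rt; then K2CO3, THF/MeOH/H2O, rt, 1 h; 10% citric acid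
Reagents that add atoms: TIPSCl, CC(C)[Si](Cl)(C(C)C)C(C)C
Why: This is the same silyl protection and selective silyl-ester hydrolysis as Step 1, and the E-cinnamate is inert to it.

**Step 6**
Reactants: 7 (2.0 equiv); 9 (1.0 equiv)
Product: 10, (2R,3R)-4-hydroxy-2,3-bis[3-methoxy-4-(triisopropylsilyloxy)benzyl]butyl (E)-3-[3-methoxy-4-(triisopropylsilyloxy)phenyl]prop-2-enoate (tri-O-TIPS-hanultarin)
Conditions: EDC·HCl (1.2 equiv), DMAP (0.2 equiv), CH2Cl2, 0 °C → rt, 9 added by syringe pump over 4 h; unreacted 7 recovered by chromatography and recycled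
Reagents that add atoms: acid 9 (acyl donor), COc1cc(/C=C/C(=O)O)ccc1O[Si](C(C)C)(C(C)C)C(C)C
Why: In this Steglich esterification of a C2-symmetric diol, the hydroxyls are homotopic so only one monoester can form, the twofold excess of diol statistically limits the diester (about 75% mono on acid, about 86% on diol consumed), and the stereocentres are not involved.

**Step 7**
Reactants: 10
Product: 11, hanultarin
Conditions: TBAF (3.3 equiv), AcOH (3.6 equiv), THF, 0 °C, 1 h, protected from light
Reagents that add atoms: none
Why: In this fluoride desilylation, aryl TIPS ethers cleave rapidly because phenoxide is a good leaving group, the AcOH buffer keeps the phenoxides from attacking the cinnamate ester, and any 1,4-acyl shift regenerates the same molecule.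

## Compound list
1 | 3-(4-hydroxy-3-methoxyphenyl)propanoic acid | COc1cc(CCC(=O)O)ccc1O | starting material
2 | chlorotriisopropylsilane | CC(C)[Si](Cl)(C(C)C)C(C)C | starting material
3 | 3-[3-methoxy-4-(TIPSO)phenyl]propanoic acid | COc1cc(CCC(=O)O)ccc1O[Si](C(C)C)(C(C)C)C(C)C | intermediate
4 | (4S)-4-isopropyl-1,3-oxazolidin-2-one | CC(C)[C@H]1COC(=O)N1 | starting material
5 | (4S)-N-acyl oxazolidinone | COc1cc(CCC(=O)N2[C@@H](C(C)C)COC2=O)ccc1O[Si](C(C)C)(C(C)C)C(C)C | intermediate
6 | (2R,3R)-dibenzylsuccinyl bis-imide | O=C(N1[C@@H](C(C)C)COC1=O)[C@H](Cc1ccc(O[Si](C(C)C)(C(C)C)C(C)C)c(OC)c1)[C@@H](Cc1ccc(O[Si](C(C)C)(C(C)C)C(C)C)c(OC)c1)C(=O)N1[C@@H](C(C)C)COC1=O | intermediate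
7 | 4,4′-di-O-TIPS-(−)-secoisolariciresinol, (2R,3R) | OC[C@H](Cc1ccc(O[Si](C(C)C)(C(C)C)C(C)C)c(OC)c1)[C@@H](Cc1ccc(O[Si](C(C)C)(C(C)C)C(C)C)c(OC)c1)CO | intermediate
8 | (E)-ferulic acid | COc1cc(/C=C/C(=O)O)ccc1O | starting material
9 | (E)-4-O-TIPS-ferulic acid | COc1cc(/C=C/C(=O)O)ccc1O[Si](C(C)C)(C(C)C)C(C)C | intermediate
10 | tri-O-TIPS-hanultarin | COc1cc(/C=C/C(=O)OC[C@H](Cc2ccc(O[Si](C(C)C)(C(C)C)C(C)C)c(OC)c2)[C@H](CO)Cc2ccc(O[Si](C(C)C)(C(C)C)C(C)C)c(OC)c2)ccc1O[Si](C(C)C)(C(C)C)C(C)C | intermediate
11 | hanultarin | COc1cc(/C=C/C(=O)OC[C@H](Cc2ccc(O)c(OC)c2)[C@H](CO)Cc2ccc(O)c(OC)c2)ccc1O | target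

## Summary
Total step count: 7
Longest linear sequence: 6 (1 → 3 → 5 → 6 → 7 → 10 → 11)

Steps most likely to fail:
1. **Step 3, oxidative homocoupling.** The risks are modest yield or dr, protonated 5 being returned, and TiCl4 attacking the guaiacyl silyl ether.
   Fallback: give up dimerisation and build the two centres stepwise from the same imide 5.
   - NaHMDS and tert-butyl bromoacetate give the (R)-succinate.
   - LiBH4 reduction followed by acid lactonisation gives the (R)-β-benzyl-γ-butyrolactone.
   - LDA and 3-methoxy-4-(TIPSO)benzyl bromide give the trans-(3R,4R)-lactone.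
   - LiAlH4 reduction gives 7.
2. **Step 6, monoacylation.** The risk is more diester than statistics predict, or a tedious recycle of 7.
   Fallback: replace statistical control with template control. Pre-form the seven-membered dibutylstannylene acetal of 7 (Bu2SnO, toluene, Dean–Stark). Treat it with 1.0 equiv of the acid chloride of 9. After the first acylation the remaining O–SnBu2Cl alkoxide is deactivated, which stops the reaction at the monoester.
3. **Step 4, reduction of the hindered bis-imide.** The risks are endocyclic oxazolidinone opening and incomplete reduction.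
   Fallback: separate auxiliary removal from reduction. Hydrolyse with LiOH/H2O2 (THF/H2O, 0 °C) to the (2R,3R)-dibenzylsuccinic acid, recovering the auxiliary. Then reduce the diacid to 7 with BH3·SMe2.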